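**Strategy.** The target is treated as a C2-symmetric 5,5'-linked bis-tetrahydrofuran in which one half has been isomerised. The tetralin half differs from the tetrahydrofuran half only in that benzylic C1 is bonded to C8a of vanillyl ring D instead of the ring oxygen, while C2 and C3 keep the configuration of the tetrahydrofuran CH(CH2OH) and C(OH) carbons. Acid therefore opens the tetrahydrofuran on ring C, the only ring with a free para-hydroxyl, and Friedel–Crafts closure forms C1–C8a, the tetralin and the C1 stereocentre in one operation. The precursor is the all-cis bis-tetrahydrofuran penta-acetate with ring C phenol alone free, built two-directionally from a differentially protected dehydrodivanillin and a malic-acid-derived lactone.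

Key step: step 15

**Remarks on the chemistry**
- Labels: ring A and ring B are the vanillyl and biaryl rings of the arm that stays a tetrahydrofuran; ring C and ring D are the biaryl and vanillyl rings of the arm that rearranges. The tetrahydrofuran is numbered O1, C2 (aryl), C3 (CH2OH), C4 (OH, benzyl), C5.
- Stereochemical reading of the target: each tetrahydrofuran is (2R,3R,4S), with aryl, hydroxymethyl and benzyl all cis. The tetralin is (1S,2S,3S), with ring C trans to the C2 hydroxymethyl.
- Because the benzylic centre of the retained ring is cis to C3, an acid-mediated ether closure (which would give the trans ring) is not used. Both rings are closed by hemiketal reduction.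
- Precursor design: ring D is acetylated like ring A, since its oxygen is meta to the attacking carbon and need not be free. The two arms are then identical, the skeleton is built in one two-directional sequence, and acetyl transfer between the ring B and ring C oxygens is degenerate before the key step.
- Assumption: (S)-malic acid, (4-benzyloxy-3-methoxyphenyl)methanol and vanillin are taken as commercial.

**Route**

Step 1
Reactants: 1 (S)-malic acid
Product: 2 2-[(2S,4S)-2-tert-butyl-5-oxo-1,3-dioxolan-4-yl]acetic acid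
Conditions: t-BuCHO, TsOH·H2O (cat.), H2SO4 (cat.), pentane, reflux, Dean–Stark; recrystallise
Reagents that add atoms: pivalaldehyde, CC(C)(C)C=O
Why: Acid-catalysed acetalisation of the α-hydroxy acid gives the dioxolanone, and under equilibrating conditions the cis isomer (tert-butyl and CH2CO2H on one face, new acetal centre S) should predominate and crystallise.

Step 2
Reactants: 3 (4-benzyloxy-3-methoxyphenyl)methanol
Product: 4 4-benzyloxy-3-methoxybenzyl bromide
Conditions: PBr3, Et2O, 0 °C; used at once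
Reagents that add atoms: phosphorus tribromide, BrP(Br)Br
Why: Bromination of an electron-rich benzylic alcohol with PBr3 (nucleophilic substitution at the benzylic carbon) is routine, and the labile bromide is not stored.

Step 3
Reactants: 2 cis-dioxolanone acid; 4 benzyl bromide
Product: 5 2-[(2S,4S)-4-(4-benzyloxy-3-methoxybenzyl)-2-tert-butyl-5-oxo-1,3-dioxolan-4-yl]acetic acid
Conditions: LiN(SiMe3)2 (2.2 equiv), THF, −78 °C; 4 (1.2 equiv), −78 → −20 °C; aq. HCl work-up
Reagents that add atoms: none
Why: Enolate alkylation with self-regeneration of the stereocentre: the dianion (carboxylate plus dioxolanone enolate) is benzylated on the face opposite the tert-butyl group, so the benzyl group takes the place of the original hydrogen and the quaternary carbinol centre is set as S.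

Step 4
Reactants: 5 benzylated dioxolanone acid
Product: 7 (4S)-4-[(4-benzyloxy-3-methoxyphenyl)methyl]-4-hydroxyoxolan-2-one, via dihydroxy acid 6 (not isolated)
Conditions: NaH (1.05 equiv), THF, 0 °C; LiBH4 (3 equiv), 0 → 40 °C; 2 M HCl, rt
Reagents that add atoms: none
Why: Chemoselective borohydride reduction of the dioxolanone carbonyl (an ester) beside an inert carboxylate salt releases the tertiary and the new primary alcohol, and acidification closes the γ-lactone onto the primary hydroxyl without touching the quaternary centre.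

Step 5
Reactants: 7 hydroxy lactone
Product: 8 (4S)-4-[(4-benzyloxy-3-methoxyphenyl)methyl]-4-(trimethylsilyloxy)oxolan-2-one
Conditions: Me3SiCl, imidazole, DMF, rt
Reagents that add atoms: chlorotrimethylsilane, C[Si](C)(C)Cl
Why: Silylation of the tertiary alcohol avoids a dianion in the aldol and leaves the benzyl group as the larger and better-donor substituent on C4, the small OSiMe3 group being the lesser one.

Step 6
Reactants: 9 vanillin (2 equiv)
Product: 10 dehydrodivanillin
Conditions: 9 (2.0 equiv), Na2S2O8 (1.1 equiv), FeSO4·7H2O (cat.), H2O, 50 °C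
Reagents that add atoms: vanillin (second molecule), COc1cc(C=O)ccc1O
Why: Oxidative phenol coupling (iron-catalysed persulfate oxidation) joins two molecules of vanillin: each phenoxyl radical reacts through its free ortho carbon because the para position is blocked, and tautomerisation restores both phenols.

Step 7
Reactants: 10 dehydrodivanillin
Product: 11 mono-benzyl ether of dehydrodivanillin
Conditions: BnBr (1.0 equiv), KHCO3 (1.1 equiv), DMF, 40 °C
Reagents that add atoms: benzyl bromide, BrCc1ccccc1
Why: Williamson etherification in which the hydrogen-bonded monoanion of the 2,2'-biphenol should react once with one equivalent of mild base and halide; diol and bis-ether are separable and can be recycled.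

Step 8
Reactants: 11 mono-benzyl ether
Product: 12 benzyl silyl dialdehyde
Conditions: iPr3SiOTf, 2,6-lutidine, CH2Cl2, 0 °C
Reagents that add atoms: triisopropylsilyl trifluoromethanesulfonate, CC(C)[Si](C(C)C)(C(C)C)OS(=O)(=O)C(F)(F)F
Why: Silylation of the remaining hindered phenol with the silyl triflate gives an ether that should survive enolate, hydride, Lewis acid and hydrogenolysis steps and is later removed by fluoride.

Step 9
Reactants: 8 silyl lactone; 12 benzyl silyl dialdehyde
Product: 14 bis-aldol diol, via bis-silyl aldol adduct 13 (not isolated)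
Conditions: 8 (2.6 equiv), LiN(iPr)2 (2.5 equiv), THF, −78 °C; 12, −78 °C; AcOH quench; PPTS (cat.), MeOH, 0 °C
Reagents that add atoms: none
Why: Two-directional lithium-enolate aldol addition in which each aldehyde should be attacked on the enolate face anti to the benzyl group of the adjacent quaternary carbon, setting C3 of each lactone as R; the carbinol centres form as a mixture that is erased in step 11, and mild methanolysis removes the silyl ethers.

Step 10
Reactants: 14 bis-aldol diol
Product: 15 octaol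
Conditions: LiBH4 (6 equiv), THF, 0 °C → rt; MeOH then H2O
Reagents that add atoms: none
Why: Ester reduction with LiBH4 opens both lactones to 1,4-diols without touching aryl ethers or any stereocentre.

Step 11
Reactants: 15 octaol
Product: 17 bis-hemiketal, via diketone 16 (not isolated)
Conditions: activated MnO2 (excess), acetone, rt
Reagents that add atoms: none
Why: Chemoselective benzylic oxidation with MnO2 converts only the two secondary benzylic alcohols to aryl ketones, each of which is trapped by its γ-hydroxyl as the five-membered hemiketal, so both carbinol epimers converge.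

Step 12
Reactants: 17 bis-hemiketal
Product: 18 all-cis bis-tetrahydrofuran
Conditions: Et3SiH, BF3·OEt2, CH2Cl2/MeCN, −78 → −40 °C; Et3N then aq. NaHCO3 at low temperature
Reagents that add atoms: none
Why: Silane–Lewis acid reduction of a cyclic hemiketal (ionic hydrogenation, as used for C-aryl glycosides and 2-aryl-tetrahydrofuran lignans): hydride should add to the aryl oxocarbenium ion from the face opposite the C3 hydroxymethyl and C4 benzyl groups, placing the aryl group cis to both and setting C2 as R in each ring.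

Step 13
Reactants: 18 all-cis bis-tetrahydrofuran
Product: 20 penta-acetate silyl ether, via triphenol 19 (not isolated)
Conditions: H2 (1 atm), 10% Pd/C, EtOAc, rt; filter; Ac2O, pyridine, rt
Reagents that add atoms: acetic anhydride, CC(=O)OC(C)=O
Why: Neutral hydrogenolysis removes the three aryl benzyl ethers, and the crude triphenol, whose ring B tetrahydrofuran is now acid-labile, is acetylated at once at the three phenols and two primary alcohols (tertiary alcohols do not react without DMAP).

Step 14
Reactants: 20 penta-acetate silyl ether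
Product: 21 key-step precursor
Conditions: Bu4NF, AcOH, THF, 0 °C → rt
Reagents that add atoms: none
Why: Fluoride cleavage of the aryl silyl ether under acetic acid buffering should leave the acetates intact, and any acetyl shift between the ring B and ring C oxygens is degenerate because the arms are identical.

Step 15
Reactants: 21 key-step precursor
Product: 22 tetrahydrofuran–tetralin penta-acetate
Conditions: CF3CO2H (10 equiv), CH2Cl2, 0 °C; aq. NaHCO3 quench
Reagents that add atoms: none
Why: CF3CO2H protonates O1 of the tetrahydrofuran on ring C and the free para-hydroxyl pushes out the C2–O1 bond to give a para-quinone-methide-type benzylic cation, which is attacked by the ring D carbon para to OMe to form C1–C8a; loss of the arene proton is irreversible, whereas reclosure to either tetrahydrofuran epimer or capture by the neighbouring acetate is reversible. The closest known reaction type is the acid-induced isomerisation of 2-aryl-4-benzyl-4-hydroxytetrahydrofuran lignans to 1-aryltetralins (intramolecular Friedel–Crafts alkylation). The six-membered ring closes 6-exo-trig at the exocyclic quinone-methide carbon (6-endo with respect to the arene π bond of ring D). The new C1 centre is controlled by the C2 CH2OAc group, since in the chair-like transition state ring C lies pseudo-equatorial and trans to it (1S), whatever the benzylic configuration of 21. Two selectivities are needed: only the ring C arm may ionise, which the free phenol versus the non-donating aryl acetate on ring B secures, and only the position para to OMe may attack, which is the sole unhindered and activated carbon ortho to the tether.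

Step 16
Reactants: 22 tetrahydrofuran–tetralin penta-acetate
Product: 23 target CNP0344108.1
Conditions: K2CO3 (2 equiv), MeOH (degassed), 0 °C → rt; AcOH to pH 6–7
Reagents that add atoms: none
Why: Base-catalysed transesterification (Zemplén-type methanolysis) should remove all five acetates without affecting the benzylic ether of the retained ring or any stereocentre, and the near-neutral work-up protects the now acid-labile para-hydroxybenzylic tetrahydrofuran.

**Compound list**

1 | (S)-malic acid | OC(=O)C[C@H](O)C(=O)O | starting material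
2 | 2-[(2S,4S)-2-tert-butyl-5-oxo-1,3-dioxolan-4-yl]acetic acid (tert-butyl and CH2CO2H cis) | OC(=O)C[C@@H]1O[C@H](C(C)(C)C)OC1=O | intermediate
3 | (4-benzyloxy-3-methoxyphenyl)methanol | COc1cc(CO)ccc1OCc1ccccc1 | starting material
4 | 4-benzyloxy-3-methoxybenzyl bromide | COc1cc(CBr)ccc1OCc1ccccc1 | intermediate
5 | 2-[(2S,4S)-4-(4-benzyloxy-3-methoxybenzyl)-2-tert-butyl-5-oxo-1,3-dioxolan-4-yl]acetic acid (benzyl trans to tert-butyl) | OC(=O)C[C@]1(Cc2ccc(OCc3ccccc3)c(OC)c2)O[C@H](C(C)(C)C)OC1=O | intermediate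
6 | (3S)-3-[(4-benzyloxy-3-methoxyphenyl)methyl]-3,4-dihydroxybutanoic acid | OC(=O)C[C@](O)(CO)Cc1ccc(OCc2ccccc2)c(OC)c1 | intermediate
7 | (4S)-4-[(4-benzyloxy-3-methoxyphenyl)methyl]-4-hydroxyoxolan-2-one | O=C1C[C@@](O)(Cc2ccc(OCc3ccccc3)c(OC)c2)CO1 | intermediate
8 | (4S)-4-[(4-benzyloxy-3-methoxyphenyl)methyl]-4-(trimethylsilyloxy)oxolan-2-one | O=C1C[C@@](O[Si](C)(C)C)(Cc2ccc(OCc3ccccc3)c(OC)c2)CO1 | intermediate
9 | vanillin | COc1cc(C=O)ccc1O | starting material
10 | dehydrodivanillin (6,6'-dihydroxy-5,5'-dimethoxybiphenyl-3,3'-dicarbaldehyde) | COc1cc(C=O)cc(-c2cc(C=O)cc(OC)c2O)c1O | intermediate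
11 | 6-benzyloxy-6'-hydroxy-5,5'-dimethoxybiphenyl-3,3'-dicarbaldehyde | COc1cc(C=O)cc(-c2cc(C=O)cc(OC)c2O)c1OCc1ccccc1 | intermediate
12 | 6-benzyloxy-5,5'-dimethoxy-6'-(triisopropylsilyloxy)biphenyl-3,3'-dicarbaldehyde (benzyl on ring B, silyl on ring C) | COc1cc(C=O)cc(-c2cc(C=O)cc(OC)c2O[Si](C(C)C)(C(C)C)C(C)C)c1OCc1ccccc1 | intermediate
13 | bis-silyl aldol adduct: each formyl carbon of 12 is a CH(OH) bonded to C3 of a (3R,4S)-4-(4-benzyloxy-3-methoxybenzyl)-4-(trimethylsilyloxy)oxolan-2-one; carbinol carbons epimeric | COc1cc(C(O)[C@H]2C(=O)OC[C@]2(O[Si](C)(C)C)Cc2ccc(OCc3ccccc3)c(OC)c2)cc(-c2cc(C(O)[C@H]3C(=O)OC[C@]3(O[Si](C)(C)C)Cc3ccc(OCc4ccccc4)c(OC)c3)cc(OC)c2O[Si](C(C)C)(C(C)C)C(C)C)c1OCc1ccccc1 | intermediate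
14 | bis-aldol diol: as 13 with both tertiary hydroxyls free | COc1cc(C(O)[C@H]2C(=O)OC[C@]2(O)Cc2ccc(OCc3ccccc3)c(OC)c2)cc(-c2cc(C(O)[C@H]3C(=O)OC[C@]3(O)Cc3ccc(OCc4ccccc4)c(OC)c3)cc(OC)c2O[Si](C(C)C)(C(C)C)C(C)C)c1OCc1ccccc1 | intermediate
15 | octaol: each biaryl ring carries a (2R,3S)-1,3,4-trihydroxy-2-(hydroxymethyl)-3-(4-benzyloxy-3-methoxybenzyl)butyl chain, C1 epimeric | COc1cc(C(O)[C@@H](CO)[C@](O)(CO)Cc2ccc(OCc3ccccc3)c(OC)c2)cc(-c2cc(C(O)[C@@H](CO)[C@](O)(CO)Cc3ccc(OCc4ccccc4)c(OC)c3)cc(OC)c2O[Si](C(C)C)(C(C)C)C(C)C)c1OCc1ccccc1 | intermediate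
16 | diketone: both C1 carbinols of 15 oxidised to aryl ketones | COc1cc(C(=O)[C@@H](CO)[C@](O)(CO)Cc2ccc(OCc3ccccc3)c(OC)c2)cc(-c2cc(C(=O)[C@@H](CO)[C@](O)(CO)Cc3ccc(OCc4ccccc4)c(OC)c3)cc(OC)c2O[Si](C(C)C)(C(C)C)C(C)C)c1OCc1ccccc1 | intermediate
17 | bis-hemiketal: each arm a 2-aryl-2-hydroxy-3-(hydroxymethyl)-4-(4-benzyloxy-3-methoxybenzyl)oxolan-4-ol, C3 and C4 as in 18, anomeric mixture | COc1cc(C2(O)OC[C@](O)(Cc3ccc(OCc4ccccc4)c(OC)c3)[C@@H]2CO)cc(-c2cc(C3(O)OC[C@](O)(Cc4ccc(OCc5ccccc5)c(OC)c4)[C@@H]3CO)cc(OC)c2O[Si](C(C)C)(C(C)C)C(C)C)c1OCc1ccccc1 | intermediate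
18 | all-cis bis-tetrahydrofuran: both arms (2R,3R,4S)-2-aryl-3-(hydroxymethyl)-4-(4-benzyloxy-3-methoxybenzyl)oxolan-4-ol; ring B O-benzyl, ring C O-Si(iPr)3 | COc1cc([C@@H]2OC[C@](O)(Cc3ccc(OCc4ccccc4)c(OC)c3)[C@@H]2CO)cc(-c2cc([C@@H]3OC[C@](O)(Cc4ccc(OCc5ccccc5)c(OC)c4)[C@@H]3CO)cc(OC)c2O[Si](C(C)C)(C(C)C)C(C)C)c1OCc1ccccc1 | intermediate
19 | triphenol: as 18 with ring A, ring B and ring D phenols free, ring C still silylated | COc1cc([C@@H]2OC[C@](O)(Cc3ccc(O)c(OC)c3)[C@@H]2CO)cc(-c2cc([C@@H]3OC[C@](O)(Cc4ccc(O)c(OC)c4)[C@@H]3CO)cc(OC)c2O[Si](C(C)C)(C(C)C)C(C)C)c1O | intermediate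
20 | penta-acetate silyl ether: ring A, ring B, ring D O-acetyl, both CH2OAc, ring C O-Si(iPr)3 | COc1cc([C@@H]2OC[C@](O)(Cc3ccc(OC(C)=O)c(OC)c3)[C@@H]2COC(C)=O)cc(-c2cc([C@@H]3OC[C@](O)(Cc4ccc(OC(C)=O)c(OC)c4)[C@@H]3COC(C)=O)cc(OC)c2O[Si](C(C)C)(C(C)C)C(C)C)c1OC(C)=O | intermediate
21 | key-step precursor: bis-tetrahydrofuran penta-acetate with ring C phenol free | COc1cc([C@@H]2OC[C@](O)(Cc3ccc(OC(C)=O)c(OC)c3)[C@@H]2COC(C)=O)cc(-c2cc([C@@H]3OC[C@](O)(Cc4ccc(OC(C)=O)c(OC)c4)[C@@H]3COC(C)=O)cc(OC)c2O)c1OC(C)=O | intermediate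
22 | key-step product: ring B arm unchanged; ring C bears C1 of a (1S,2S,3S)-7-acetoxy-2-(acetoxymethyl)-3-hydroxy-3-(hydroxymethyl)-6-methoxy-1,2,3,4-tetrahydronaphthalene | COc1cc([C@@H]2OC[C@](O)(Cc3ccc(OC(C)=O)c(OC)c3)[C@@H]2COC(C)=O)cc(-c2cc([C@H]3c4cc(OC(C)=O)c(OC)cc4C[C@@](O)(CO)[C@@H]3COC(C)=O)cc(OC)c2O)c1OC(C)=O | intermediate
23 | CNP0344108.1 | COc1cc(C[C@@]2(O)CO[C@@H](c3cc(OC)c(O)c(-c4cc([C@H]5c6cc(O)c(OC)cc6C[C@@](O)(CO)[C@@H]5CO)cc(OC)c4O)c3)[C@H]2CO)ccc1O | target

**Step count and risk**

Total steps: 16. Longest linear sequence: 12 steps (1, 3, 4, 5, 9, 10, 11, 12, 13, 14, 15, 16).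

Steps most likely to fail:

1. Step 15 (key step). Acetyl transfer from the ring B oxygen to the neighbouring ring C oxygen during the acid treatment would unmask ring B, so that the retained tetrahydrofuran also ionises (epimerisation or a second cyclisation); slow Friedel–Crafts capture would prolong the exposure. Fallback with a blocking group that cannot migrate: setting out from triphenol 19, phenol-selective sulfonylation (TsCl, K2CO3, acetone) gives the tris(4-methylbenzenesulfonate) F1. Bu4NF/AcOH frees ring C to give the mono-phenol F2. CF3CO2H in CH2Cl2/(CF3)2CHOH gives the tetrahydrofuran–tetralin tris(tosylate) F3. KOH in degassed aqueous MeOH at 60 °C cleaves the aryl sulfonates and the route is rejoined at 23.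

2. Step 9. Poor facial selectivity at the lactone α-carbon, or β-elimination of the siloxide from the enolate. Fallback with an auxiliary-controlled acyclic aldol: setting out from lactone 7, 2,2-dimethoxypropane/MeOH/TsOH gives the acetonide methyl ester F4 and LiOH gives the acid F5. Mixed-anhydride coupling (t-BuCOCl, Et3N) with lithiated (S)-4-benzyloxazolidin-2-one gives the imide F6. Evans boron aldol (n-Bu2BOTf, iPr2NEt, CH2Cl2, −78 → 0 °C) with dialdehyde 12 gives the bis-syn-aldol adduct F7, in which the auxiliary fixes C2 of each chain. LiBH4 removes the auxiliaries to give the bis-diol bis-acetonide F8, and 80% aqueous AcOH at rt removes the acetonides, rejoining the route at 15 (as a single carbinol diastereomer).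

3. Step 12. Re-ionisation of the newly formed para-alkoxybenzylic ethers by the Lewis acid (epimerisation at C2, over-reduction to the ring-opened methylene compound, or premature Friedel–Crafts closure), or poor facial selectivity in the hydride delivery. Fallback that takes the hydrogen transfer out of the Lewis-acidic medium: setting out from bis-hemiketal 17, thioketalisation (PhSH, 2.2 equiv, BF3·OEt2, CH2Cl2, −78 °C; Et3N quench) gives the bis(O,S-ketal) F9 as an anomeric mixture, used crude. Radical desulfurisation (Bu3SnH, AIBN, toluene, 90 °C) generates a planar benzylic α-oxy radical at each C2, which should take its hydrogen atom from the face opposite the C3 hydroxymethyl and C4 benzyl groups under neutral conditions, and the route is rejoined at 18.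

**Further compounds**

F1 | step 15 | tris(4-methylbenzenesulfonate) of 19 at the ring A, ring B and ring D phenols, ring C still silylated | COc1cc([C@@H]2OC[C@](O)(Cc3ccc(OS(=O)(=O)c4ccc(C)cc4)c(OC)c3)[C@@H]2CO)cc(-c2cc([C@@H]3OC[C@](O)(Cc4ccc(OS(=O)(=O)c5ccc(C)cc5)c(OC)c4)[C@@H]3CO)cc(OC)c2O[Si](C(C)C)(C(C)C)C(C)C)c1OS(=O)(=O)c1ccc(C)cc1
F2 | step 15 | tris(tosylate) with ring C phenol free | COc1cc([C@@H]2OC[C@](O)(Cc3ccc(OS(=O)(=O)c4ccc(C)cc4)c(OC)c3)[C@@H]2CO)cc(-c2cc([C@@H]3OC[C@](O)(Cc4ccc(OS(=O)(=O)c5ccc(C)cc5)c(OC)c4)[C@@H]3CO)cc(OC)c2O)c1OS(=O)(=O)c1ccc(C)cc1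
F3 | step 15 | tetrahydrofuran–tetralin tris(tosylate), all alcohols free | COc1cc([C@@H]2OC[C@](O)(Cc3ccc(OS(=O)(=O)c4ccc(C)cc4)c(OC)c3)[C@@H]2CO)cc(-c2cc([C@H]3c4cc(OS(=O)(=O)c5ccc(C)cc5)c(OC)cc4C[C@@](O)(CO)[C@@H]3CO)cc(OC)c2O)c1OS(=O)(=O)c1ccc(C)cc1
F4 | step 9 | methyl 2-[(4S)-4-(4-benzyloxy-3-methoxybenzyl)-2,2-dimethyl-1,3-dioxolan-4-yl]acetate | COC(=O)C[C@@]1(Cc2ccc(OCc3ccccc3)c(OC)c2)COC(C)(C)O1
F5 | step 9 | 2-[(4S)-4-(4-benzyloxy-3-methoxybenzyl)-2,2-dimethyl-1,3-dioxolan-4-yl]acetic acid | OC(=O)C[C@@]1(Cc2ccc(OCc3ccccc3)c(OC)c2)COC(C)(C)O1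
F6 | step 9 | (4S)-4-benzyl-3-{2-[(4S)-4-(4-benzyloxy-3-methoxybenzyl)-2,2-dimethyl-1,3-dioxolan-4-yl]acetyl}oxazolidin-2-one | O=C(C[C@@]1(Cc2ccc(OCc3ccccc3)c(OC)c2)COC(C)(C)O1)N1[C@@H](Cc2ccccc2)COC1=O
F7 | step 9 | bis-syn-aldol adduct of F6 with 12 (both carbinols S, auxiliaries attached) | COc1cc([C@@H](O)[C@@H](C(=O)N2[C@@H](Cc3ccccc3)COC2=O)[C@@]2(Cc3ccc(OCc4ccccc4)c(OC)c3)COC(C)(C)O2)cc(-c2cc([C@@H](O)[C@@H](C(=O)N3[C@@H](Cc4ccccc4)COC3=O)[C@@]3(Cc4ccc(OCc5ccccc5)c(OC)c4)COC(C)(C)O3)cc(OC)c2O[Si](C(C)C)(C(C)C)C(C)C)c1OCc1ccccc1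
F8 | step 9 | bis-diol bis-acetonide after reductive removal of the auxiliaries | COc1cc([C@@H](O)[C@@H](CO)[C@@]2(Cc3ccc(OCc4ccccc4)c(OC)c3)COC(C)(C)O2)cc(-c2cc([C@@H](O)[C@@H](CO)[C@@]3(Cc4ccc(OCc5ccccc5)c(OC)c4)COC(C)(C)O3)cc(OC)c2O[Si](C(C)C)(C(C)C)C(C)C)c1OCc1ccccc1
F9 | step 12 | bis(O,S-ketal): each arm a 2-aryl-2-(phenylsulfanyl)-3-(hydroxymethyl)-4-(4-benzyloxy-3-methoxybenzyl)oxolan-4-ol, C3 and C4 as in 18, anomeric mixture | COc1cc(C2(Sc3ccccc3)OC[C@](O)(Cc3ccc(OCc4ccccc4)c(OC)c3)[C@@H]2CO)cc(-c2cc(C3(Sc4ccccc4)OC[C@](O)(Cc4ccc(OCc5ccccc5)c(OC)c4)[C@@H]3CO)cc(OC)c2O[Si](C(C)C)(C(C)C)C(C)C)c1OCc1ccccc1
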